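**Retrosynthetic overview** (rings lettered A–F from the 2,4,6-trihydroxyphenoxy end to the 3,4,5-trihydroxyphenoxy end)
- The target is the fifteen-fold O-demethylation product of the hexamer pentadecamethyl ether; no ring is built, all six benzene rings are bought.
- Feature: the oxygens between rings C/D and D/E each sit on a crowded carbon (C-6 of ring C, between O–B and OMe; C-4 of ring D, between two OMe-bearing carbons) and bind C-1 of ring D or E, a carbon flanked by two C–H and para to that ring's own crowded oxygen. This is the imprint of a 4-oxy-3,5-dimethoxybenzoate ester that has lost CO.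
- Key disconnection: both ethers come from the diester A–B–C–O–CO–D–O–CO–E–F by twofold nickel-catalysed carbon monoxide extrusion.
- The diester comes from the A–B–C phenol and the D–E–F acyl chloride; D–E–F comes from syringaldehyde acylated by the E–F acid (Chan–Lam coupling on methyl syringate), then Pinnick oxidation.
- A–B–C comes from two rounds of copper-catalysed coupling of a crowded phenol with a bromobenzaldehyde, each followed by Baeyer–Villiger oxidation. Joining order: A–B, A–B–C, E–F, D–E–F (ester), C–D (ester), then C–O–D and D–O–E together.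

Key step: step 13

Remark: the target has no stereocentre and its diaryl ether axes rotate freely, so it is achiral and needs no enantiocontrol; 4-bromo-2,6-dimethoxybenzaldehyde, methyl syringate and syringaldehyde are taken as purchased.

**Route**

Step 1
Reactants: 1 5-bromo-1,2,3-trimethoxybenzene
Product: 2 6-bromo-2,3,4-trimethoxybenzaldehyde
Conditions: Cl2CHOMe, TiCl4, CH2Cl2, −10 to 0 °C; then ice/aq. HCl
Reagents that add atoms: dichloromethyl methyl ether, COC(Cl)Cl (formyl carbon); water, O (carbonyl oxygen on work-up)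
Why: Rieche formylation; the two free ring positions of 1 are equivalent and each lies para to one methoxy group and ortho to another, so a single aldehyde with the bromine ortho to the formyl group should form.

Step 2
Reactants: 3 2,4,6-trimethoxyphenol; 4 4-bromo-2,6-dimethoxybenzaldehyde
Product: 5 2,6-dimethoxy-4-(2,4,6-trimethoxyphenoxy)benzaldehyde
Conditions: CuI (10 mol%), picolinic acid (20 mol%), K3PO4, DMSO, 90 °C, Ar
Reagents that add atoms: none
Why: Ullmann-type copper-catalysed C–O coupling; the para-formyl group makes bromide 4 electron-poor and it has no ortho substituent, while the picolinic acid system is known to accept doubly ortho-substituted phenols.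

Step 3
Reactants: 5 2,6-dimethoxy-4-(2,4,6-trimethoxyphenoxy)benzaldehyde
Product: 7 2,6-dimethoxy-4-(2,4,6-trimethoxyphenoxy)phenol, via aryl formate 6 (not isolated)
Conditions: mCPBA, CH2Cl2, 0 °C to rt; then K2CO3 (cat.), MeOH, rt
Reagents that add atoms: mCPBA, O=C(OO)c1cccc(Cl)c1
Why: Baeyer–Villiger (Dakin-type) oxidation; the aryl group with two ortho methoxy groups and a para aryloxy group should migrate far faster than hydride, and the formate is then removed by base-catalysed methanolysis.

Step 4
Reactants: 7 2,6-dimethoxy-4-(2,4,6-trimethoxyphenoxy)phenol; 2 6-bromo-2,3,4-trimethoxybenzaldehyde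
Product: 8 6-[2,6-dimethoxy-4-(2,4,6-trimethoxyphenoxy)phenoxy]-2,3,4-trimethoxybenzaldehyde
Conditions: CuI (20 mol%), picolinic acid (40 mol%), K3PO4, DMSO, 100 °C, Ar
Reagents that add atoms: none
Why: Ullmann-type C–O coupling; the ortho-formyl group activates bromide 2 towards copper and is its only ortho substituent, so the crowding lies on the phenoxide, the partner that tolerates it.

Step 5
Reactants: 8 6-[2,6-dimethoxy-4-(2,4,6-trimethoxyphenoxy)phenoxy]-2,3,4-trimethoxybenzaldehyde
Product: 10 6-[2,6-dimethoxy-4-(2,4,6-trimethoxyphenoxy)phenoxy]-2,3,4-trimethoxyphenol, via aryl formate 9 (not isolated)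
Conditions: mCPBA, CH2Cl2, 0 °C to rt; then K2CO3 (cat.), MeOH, rt
Reagents that add atoms: mCPBA, O=C(OO)c1cccc(Cl)c1
Why: Baeyer–Villiger oxidation; the formyl group sits between an aryloxy and a methoxy group with a para methoxy group, so aryl migration should dominate and methanolysis of the formate should give the ring C phenol.

Step 6
Reactants: 11 methyl syringate (methyl 4-hydroxy-3,5-dimethoxybenzoate); 12 3,4,5-trimethoxyphenylboronic acid
Product: 13 methyl 3,5-dimethoxy-4-(3,4,5-trimethoxyphenoxy)benzoate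
Conditions: Cu(OAc)2 (1.5 equiv), pyridine, 4 Å MS, CH2Cl2, dry air, rt
Reagents that add atoms: none
Why: Chan–Lam–Evans oxidative C–O coupling, which is established for doubly ortho-substituted phenols and runs at room temperature without strong base, so the methyl ester is untouched.

Step 7
Reactants: 13 methyl 3,5-dimethoxy-4-(3,4,5-trimethoxyphenoxy)benzoate
Product: 14 3,5-dimethoxy-4-(3,4,5-trimethoxyphenoxy)benzoic acid
Conditions: LiOH·H2O, THF/MeOH/H2O, 50 °C; then 1 M HCl
Reagents that add atoms: lithium hydroxide, [Li+].[OH-] (hydroxyl oxygen of the acid)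
Why: Ester saponification; the diaryl ether and the aryl methyl ethers are inert to aqueous hydroxide.

Step 8
Reactants: 14 3,5-dimethoxy-4-(3,4,5-trimethoxyphenoxy)benzoic acid
Product: 15 3,5-dimethoxy-4-(3,4,5-trimethoxyphenoxy)benzoyl chloride
Conditions: (COCl)2, DMF (cat.), CH2Cl2, 0 °C to rt; evaporate
Reagents that add atoms: oxalyl chloride, ClC(=O)C(Cl)=O
Why: Acyl chloride formation through the Vilsmeier-type chloroiminium catalyst; the by-products are gases and no acid-labile group is present.

Step 9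
Reactants: 15 3,5-dimethoxy-4-(3,4,5-trimethoxyphenoxy)benzoyl chloride; 16 syringaldehyde (4-hydroxy-3,5-dimethoxybenzaldehyde)
Product: 17 4-formyl-2,6-dimethoxyphenyl 3,5-dimethoxy-4-(3,4,5-trimethoxyphenoxy)benzoate
Conditions: Et3N, DMAP (cat.), CH2Cl2, 0 °C to rt
Reagents that add atoms: none
Why: DMAP-catalysed O-acylation through the acylpyridinium ion; ester formation is little affected by the two ortho methoxy groups of the phenol and the aldehyde does not react.

Step 10
Reactants: 17 4-formyl-2,6-dimethoxyphenyl 3,5-dimethoxy-4-(3,4,5-trimethoxyphenoxy)benzoate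
Product: 18 4-{[3,5-dimethoxy-4-(3,4,5-trimethoxyphenoxy)benzoyl]oxy}-3,5-dimethoxybenzoic acid
Conditions: NaClO2, NaH2PO4, 2-methyl-2-butene, t-BuOH/THF/H2O, 0 °C to rt
Reagents that add atoms: sodium chlorite, [Na+].[O-]Cl=O
Why: Pinnick oxidation at about pH 4 converts the aldehyde to the acid without touching the aryl ester, and the alkene traps hypochlorous acid before it can chlorinate the electron-rich rings.

Step 11
Reactants: 18 4-{[3,5-dimethoxy-4-(3,4,5-trimethoxyphenoxy)benzoyl]oxy}-3,5-dimethoxybenzoic acid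
Product: 19 4-{[3,5-dimethoxy-4-(3,4,5-trimethoxyphenoxy)benzoyl]oxy}-3,5-dimethoxybenzoyl chloride
Conditions: (COCl)2, DMF (cat.), CH2Cl2, 0 °C to rt; evaporate
Reagents that add atoms: oxalyl chloride, ClC(=O)C(Cl)=O
Why: Acyl chloride formation under neutral to acidic conditions, in which the internal aryl ester is stable.

Step 12
Reactants: 10 6-[2,6-dimethoxy-4-(2,4,6-trimethoxyphenoxy)phenoxy]-2,3,4-trimethoxyphenol; 19 4-{[3,5-dimethoxy-4-(3,4,5-trimethoxyphenoxy)benzoyl]oxy}-3,5-dimethoxybenzoyl chloride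
Product: 20 6-[2,6-dimethoxy-4-(2,4,6-trimethoxyphenoxy)phenoxy]-2,3,4-trimethoxyphenyl 4-{[3,5-dimethoxy-4-(3,4,5-trimethoxyphenoxy)benzoyl]oxy}-3,5-dimethoxybenzoate
Conditions: Et3N, DMAP, CH2Cl2, 0 °C to rt
Reagents that add atoms: none
Why: DMAP-catalysed O-acylation; the acyl chloride is far more electrophilic than the aryl ester inside 19, so the crowded phenol should be acylated at the chloride only, and acylation tolerates the two ortho oxygen substituents much better than any arylation would.

Step 13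
Reactants: 20 6-[2,6-dimethoxy-4-(2,4,6-trimethoxyphenoxy)phenoxy]-2,3,4-trimethoxyphenyl 4-{[3,5-dimethoxy-4-(3,4,5-trimethoxyphenoxy)benzoyl]oxy}-3,5-dimethoxybenzoate
Product: 22 hexamer pentadecamethyl ether (A–B–C–D–E–F with all fifteen hydroxyl groups as OMe), via monoester monoether 21 (not isolated)
Conditions: Ni(cod)2 (40 mol%), dcypt [3,4-bis(dicyclohexylphosphino)thiophene] (80 mol%), K3PO4 (dried), m-xylene (0.02 M), 160 °C, Ar sweep
Reagents that add atoms: none
Why: Proposed new method: Ni(0) bound to the electron-rich chelating diphosphine should insert into each C(acyl)–O bond to give an acyl nickel(II) aryloxide, the aryl group then moves to nickel with loss of CO, and C–O reductive elimination releases the diaryl ether at the same two atoms, the D–E ester (better aryloxide leaving group, para to an acyl group) expected to react first and the C–D ester second. The closest known reaction type is the nickel- or palladium-catalysed decarbonylative diaryl ether synthesis from single aryl esters, established mainly for azinecarboxylates and not for two electron-rich benzoates in one molecule. No ring closes and no stereocentre forms. The step needs insertion into C(acyl)–O in preference to C(aryl)–OMe and it needs each aryloxide to stay with its own acyl partner; both acyl groups sit on ring carbons with two ortho hydrogens, which eases insertion and de-insertion, and the bulk of the 2,6-disubstituted aryloxides should speed reductive elimination. The chelate should hold the aryloxide on nickel, and dilution plus a steady argon sweep that carries off CO should limit aryloxide crossover and carbonyl poisoning of the catalyst.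

Step 14
Reactants: 22 hexamer pentadecamethyl ether
Product: 23 CNP0270681.0 (hexamer pentadecaphenol)
Conditions: BBr3 (excess), CH2Cl2, −78 °C to rt; then degassed MeOH/H2O
Reagents that add atoms: none
Why: Lewis acid ether cleavage; boron binds each methoxy oxygen and bromide attacks the methyl carbon by SN2, a path closed to the diaryl ether carbons, and hydrolysis of the aryl borates should free the fifteen phenols.

**Compound list**
1 | 5-bromo-1,2,3-trimethoxybenzene | COc1cc(Br)cc(OC)c1OC | starting material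
2 | 6-bromo-2,3,4-trimethoxybenzaldehyde | O=Cc1c(Br)cc(OC)c(OC)c1OC | intermediate
3 | 2,4,6-trimethoxyphenol | COc1cc(OC)c(O)c(OC)c1 | starting material
4 | 4-bromo-2,6-dimethoxybenzaldehyde | COc1cc(Br)cc(OC)c1C=O | starting material
5 | 2,6-dimethoxy-4-(2,4,6-trimethoxyphenoxy)benzaldehyde | COc1cc(OC)c(Oc2cc(OC)c(C=O)c(OC)c2)c(OC)c1 | intermediate
6 | 2,6-dimethoxy-4-(2,4,6-trimethoxyphenoxy)phenyl formate | COc1cc(OC)c(Oc2cc(OC)c(OC=O)c(OC)c2)c(OC)c1 | intermediate
7 | 2,6-dimethoxy-4-(2,4,6-trimethoxyphenoxy)phenol | COc1cc(OC)c(Oc2cc(OC)c(O)c(OC)c2)c(OC)c1 | intermediate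
8 | 6-[2,6-dimethoxy-4-(2,4,6-trimethoxyphenoxy)phenoxy]-2,3,4-trimethoxybenzaldehyde | COc1cc(OC)c(Oc2cc(OC)c(Oc3cc(OC)c(OC)c(OC)c3C=O)c(OC)c2)c(OC)c1 | intermediate
9 | 6-[2,6-dimethoxy-4-(2,4,6-trimethoxyphenoxy)phenoxy]-2,3,4-trimethoxyphenyl formate | COc1cc(OC)c(Oc2cc(OC)c(Oc3cc(OC)c(OC)c(OC)c3OC=O)c(OC)c2)c(OC)c1 | intermediate
10 | 6-[2,6-dimethoxy-4-(2,4,6-trimethoxyphenoxy)phenoxy]-2,3,4-trimethoxyphenol (A–B–C phenol) | COc1cc(OC)c(Oc2cc(OC)c(Oc3cc(OC)c(OC)c(OC)c3O)c(OC)c2)c(OC)c1 | intermediate
11 | methyl syringate | COC(=O)c1cc(OC)c(O)c(OC)c1 | starting material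
12 | 3,4,5-trimethoxyphenylboronic acid | COc1cc(B(O)O)cc(OC)c1OC | starting material
13 | methyl 3,5-dimethoxy-4-(3,4,5-trimethoxyphenoxy)benzoate | COC(=O)c1cc(OC)c(Oc2cc(OC)c(OC)c(OC)c2)c(OC)c1 | intermediate
14 | 3,5-dimethoxy-4-(3,4,5-trimethoxyphenoxy)benzoic acid (E–F acid) | OC(=O)c1cc(OC)c(Oc2cc(OC)c(OC)c(OC)c2)c(OC)c1 | intermediate
15 | 3,5-dimethoxy-4-(3,4,5-trimethoxyphenoxy)benzoyl chloride | ClC(=O)c1cc(OC)c(Oc2cc(OC)c(OC)c(OC)c2)c(OC)c1 | intermediate
16 | syringaldehyde | COc1cc(C=O)cc(OC)c1O | starting material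
17 | 4-formyl-2,6-dimethoxyphenyl 3,5-dimethoxy-4-(3,4,5-trimethoxyphenoxy)benzoate | O=Cc1cc(OC)c(OC(=O)c2cc(OC)c(Oc3cc(OC)c(OC)c(OC)c3)c(OC)c2)c(OC)c1 | intermediate
18 | 4-{[3,5-dimethoxy-4-(3,4,5-trimethoxyphenoxy)benzoyl]oxy}-3,5-dimethoxybenzoic acid (D–E–F acid) | OC(=O)c1cc(OC)c(OC(=O)c2cc(OC)c(Oc3cc(OC)c(OC)c(OC)c3)c(OC)c2)c(OC)c1 | intermediate
19 | 4-{[3,5-dimethoxy-4-(3,4,5-trimethoxyphenoxy)benzoyl]oxy}-3,5-dimethoxybenzoyl chloride | ClC(=O)c1cc(OC)c(OC(=O)c2cc(OC)c(Oc3cc(OC)c(OC)c(OC)c3)c(OC)c2)c(OC)c1 | intermediate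
20 | diester precursor: A–B–C aryl ester of the D benzoate, itself O-acylated by the E–F acid | COc1cc(OC)c(Oc2cc(OC)c(Oc3cc(OC)c(OC)c(OC)c3OC(=O)c3cc(OC)c(OC(=O)c4cc(OC)c(Oc5cc(OC)c(OC)c(OC)c5)c(OC)c4)c(OC)c3)c(OC)c2)c(OC)c1 | intermediate
21 | monoester monoether: A–B–C aryl 4-[3,5-dimethoxy-4-(3,4,5-trimethoxyphenoxy)phenoxy]-3,5-dimethoxybenzoate | COc1cc(OC)c(Oc2cc(OC)c(Oc3cc(OC)c(OC)c(OC)c3OC(=O)c3cc(OC)c(Oc4cc(OC)c(Oc5cc(OC)c(OC)c(OC)c5)c(OC)c4)c(OC)c3)c(OC)c2)c(OC)c1 | intermediate
22 | hexamer pentadecamethyl ether | COc1cc(OC)c(Oc2cc(OC)c(Oc3cc(OC)c(OC)c(OC)c3Oc3cc(OC)c(Oc4cc(OC)c(Oc5cc(OC)c(OC)c(OC)c5)c(OC)c4)c(OC)c3)c(OC)c2)c(OC)c1 | intermediate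
23 | CNP0270681.0 | Oc1cc(O)c(Oc2cc(O)c(Oc3cc(O)c(O)c(O)c3Oc3cc(O)c(Oc4cc(O)c(Oc5cc(O)c(O)c(O)c5)c(O)c4)c(O)c3)c(O)c2)c(O)c1 | target

**Step count**
Total: 14 steps. Longest linear sequence: 9 steps (steps 6 to 14, from methyl syringate).

**Steps most likely to fail**

Step 13. Insertion of nickel into two electron-rich, crowded aryl benzoates may be too slow. Bound CO may shut the catalyst down. Aryloxide exchange between metal centres or base-induced acyl transfer may scramble the fragments. The aryl nickel aryloxide may also be protonated before C–O reductive elimination. The fallback uses only the known reactions of steps 2 to 6 and sets out from phenol 10. Copper-catalysed coupling of 10 with bromide 4 (CuI, picolinic acid, K3PO4, DMSO) should give the tetramer aldehyde 4-{6-[2,6-dimethoxy-4-(2,4,6-trimethoxyphenoxy)phenoxy]-2,3,4-trimethoxyphenoxy}-2,6-dimethoxybenzaldehyde F1. Baeyer–Villiger oxidation with mCPBA should pass through the tetramer formate F2, and methanolysis should give the tetramer phenol F3. A second coupling with 4 should give the pentamer aldehyde F4, oxidation should give the pentamer formate F5, and methanolysis the pentamer phenol F6. Chan–Lam coupling of F6 with boronic acid 12 then returns to the route at 22.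

Step 14. Cleavage of fifteen methyl ethers may stall at partly methylated borate aggregates, and the freed pyrogallol-type rings may oxidise in air during isolation. The fallback sets out from 22 and changes the isolation from the free polyphenol to a stable derivative. After the boron tribromide treatment and quench, the crude material is acetylated directly (Ac2O, pyridine, DMAP) to the hexamer pentadecaacetate F7. This is purified on silica, where partly methylated congeners are removed. The acetates are then cleaved by acid-catalysed methanolysis under argon (HCl in degassed MeOH, rt), which returns to the route at 23.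

Step 4. The tri-ortho-substituted ether may form slowly at copper, so that hydrodebromination of 2, oxidation of the phenoxide of 7 or base-induced loss of the aldehyde takes over. The fallback sets out from 7 and replaces the metal-catalysed coupling by an uncatalysed addition–elimination. The known fluoroarene 5-fluoro-1,2,3-trimethoxybenzene F8, taken as purchased, is formylated under Rieche conditions to 6-fluoro-2,3,4-trimethoxybenzaldehyde F9. The phenoxide of 7 (Cs2CO3, DMSO, 120 °C) should displace the fluoride ortho to the formyl group, which returns to the route at 8.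

**Further compounds**
F1 | step 13 | 4-{6-[2,6-dimethoxy-4-(2,4,6-trimethoxyphenoxy)phenoxy]-2,3,4-trimethoxyphenoxy}-2,6-dimethoxybenzaldehyde (tetramer aldehyde) | COc1cc(OC)c(Oc2cc(OC)c(Oc3cc(OC)c(OC)c(OC)c3Oc3cc(OC)c(C=O)c(OC)c3)c(OC)c2)c(OC)c1
F2 | step 13 | tetramer formate | COc1cc(OC)c(Oc2cc(OC)c(Oc3cc(OC)c(OC)c(OC)c3Oc3cc(OC)c(OC=O)c(OC)c3)c(OC)c2)c(OC)c1
F3 | step 13 | tetramer phenol | COc1cc(OC)c(Oc2cc(OC)c(Oc3cc(OC)c(OC)c(OC)c3Oc3cc(OC)c(O)c(OC)c3)c(OC)c2)c(OC)c1
F4 | step 13 | pentamer aldehyde | COc1cc(OC)c(Oc2cc(OC)c(Oc3cc(OC)c(OC)c(OC)c3Oc3cc(OC)c(Oc4cc(OC)c(C=O)c(OC)c4)c(OC)c3)c(OC)c2)c(OC)c1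
F5 | step 13 | pentamer formate | COc1cc(OC)c(Oc2cc(OC)c(Oc3cc(OC)c(OC)c(OC)c3Oc3cc(OC)c(Oc4cc(OC)c(OC=O)c(OC)c4)c(OC)c3)c(OC)c2)c(OC)c1
F6 | step 13 | pentamer phenol | COc1cc(OC)c(Oc2cc(OC)c(Oc3cc(OC)c(OC)c(OC)c3Oc3cc(OC)c(Oc4cc(OC)c(O)c(OC)c4)c(OC)c3)c(OC)c2)c(OC)c1
F7 | step 14 | hexamer pentadecaacetate | CC(=O)Oc1cc(OC(C)=O)c(Oc2cc(OC(C)=O)c(Oc3cc(OC(C)=O)c(OC(C)=O)c(OC(C)=O)c3Oc3cc(OC(C)=O)c(Oc4cc(OC(C)=O)c(Oc5cc(OC(C)=O)c(OC(C)=O)c(OC(C)=O)c5)c(OC(C)=O)c4)c(OC(C)=O)c3)c(OC(C)=O)c2)c(OC(C)=O)c1
F8 | step 4 | 5-fluoro-1,2,3-trimethoxybenzene (purchased) | COc1cc(F)cc(OC)c1OC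
F9 | step 4 | 6-fluoro-2,3,4-trimethoxybenzaldehyde | O=Cc1c(F)cc(OC)c(OC)c1OC
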